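**Assumption:** the target has no stereocentre or stereogenic axis, so "single enantiomer" means the one achiral constitution shown; the stereocentres of the racemic cyclohexanedione intermediates are erased on aromatisation.

## Retrosynthetic overview

1. Cut the depside ester C–O bond: 3-chloro-2-hydroxy-4-methoxy-6-methylbenzoic acid 14 plus methyl orsellinate 9, acylated at its non-chelated 4-OH.
2. Both arenes come from one intermediate, methyl dihydroorsellinate 4. Bromination/dehydrobromination then hydrodebromination gives 9.
3. For 14, gem-dichlorination of 4 at C3 and loss of HCl fixes Cl between the two oxygens before the ring is aromatic; 4-O-methylation and saponification follow.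
4. The carbocycle 4 is made once: intermolecular Michael addition of methyl acetoacetate to methyl crotonate (key C–C bond), then Dieckmann closure.
5. Ring order: cyclohexanedione (step 1), then aromatised separately to ring B (steps 2–3) and ring A (step 4), then ester union (step 7).

## Route

Step 1
Reactants: 1 methyl acetoacetate; 2 methyl (E)-but-2-enoate (methyl crotonate)
Product: 4 methyl 6-methyl-2,4-dioxocyclohexane-1-carboxylate (methyl dihydroorsellinate), via keto diester Michael adduct 3 (not isolated)
Conditions: NaOMe (1.05 equiv), MeOH, reflux, 4 h; then cold 2 M HCl to pH 2, filter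
Reagents that add atoms: none
Why: Intermolecular Michael addition of the acetoacetate enolate to the crotonate β-carbon forms the C1–C6 bond and the adduct closes by Dieckmann (intramolecular Claisen) condensation through its methyl-ketone enolate, driven by the stabilised β-diketone enolate salt; the two new stereocentres are uncontrolled and are destroyed on aromatisation.

Step 2
Reactants: 4 methyl 6-methyl-2,4-dioxocyclohexane-1-carboxylate
Product: 8 methyl 3,5-dibromo-2,4-dihydroxy-6-methylbenzoate, via 3-bromo dione 5 (not isolated), via 3,3-dibromo dione 6 (not isolated), via methyl 3-bromoorsellinate 7 (not isolated)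
Conditions: Br2 (3.0 equiv), AcOH, 15 °C → rt, 16 h; filter the precipitate
Reagents that add atoms: bromine, BrBr
Why: Bromination–dehydrobromination aromatisation, in which enol bromination at C3 and loss of HBr oxidise the dione to the resorcinol and the electron-rich arene is then brominated by electrophilic aromatic substitution at its last free position, so three equivalents converge on one crystalline dibromide.

Step 3
Reactants: 8 methyl 3,5-dibromo-2,4-dihydroxy-6-methylbenzoate
Product: 9 methyl 2,4-dihydroxy-6-methylbenzoate (methyl orsellinate)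
Conditions: H2 (1 atm), 10% Pd/C, NaOAc (2.5 equiv), MeOH, rt
Reagents that add atoms: none
Why: Catalytic hydrogenolysis of both aryl C–Br bonds over Pd/C, buffered by acetate, leaves the ester, phenols and arene untouched.

Step 4
Reactants: 4 methyl 6-methyl-2,4-dioxocyclohexane-1-carboxylate
Product: 12 methyl 3-chloro-2,4-dihydroxy-6-methylbenzoate, via 3-chloro dione 10 (not isolated), via 3,3-dichloro dione 11 (not isolated)
Conditions: SO2Cl2 (2.05 equiv), CH2Cl2, 0 °C → rt; evaporate without aqueous work-up; then DMF, HCl (cat., 4 M in dioxane), 90 °C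
Reagents that add atoms: sulfuryl chloride, O=S(=O)(Cl)Cl
Why: Enol chlorination of the cyclic 1,3-dione occurs twice at C3, its most nucleophilic carbon, and on heating with HCl one chlorine shifts to an α′-carbon and leaves as HCl (dehydrochlorinative aromatisation), so the remaining chlorine is fixed between the two oxygen-bearing carbons before the ring becomes aromatic.

Step 5
Reactants: 12 methyl 3-chloro-2,4-dihydroxy-6-methylbenzoate
Product: 13 methyl 3-chloro-2-hydroxy-4-methoxy-6-methylbenzoate
Conditions: MeI (1.1 equiv), K2CO3 (1.1 equiv), acetone, reflux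
Reagents that add atoms: iodomethane, CI
Why: Williamson ether synthesis limited to one equivalent is selective for the 4-OH because the 2-OH is hydrogen-bonded to the ester carbonyl and flanked by Cl and CO2Me.

Step 6
Reactants: 13 methyl 3-chloro-2-hydroxy-4-methoxy-6-methylbenzoate
Product: 14 3-chloro-2-hydroxy-4-methoxy-6-methylbenzoic acid
Conditions: KOH (5 equiv), DMSO/H2O 4:1, 85 °C; then 2 M HCl, 0 °C, filter
Reagents that add atoms: potassium hydroxide, [K+].[OH-] (its oxygen becomes the carboxyl OH)
Why: Saponification (BAc2) of the hindered salicylate ester in hot aqueous DMSO leaves the aryl chloride and aryl methyl ether intact, and cold acidification avoids decarboxylation.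

Step 7
Reactants: 14 3-chloro-2-hydroxy-4-methoxy-6-methylbenzoic acid; 9 methyl 2,4-dihydroxy-6-methylbenzoate
Product: 16 methyl 4-[(3-chloro-2-hydroxy-4-methoxy-6-methylbenzoyl)oxy]-2-hydroxy-6-methylbenzoate (target), via acyl trifluoroacetate mixed anhydride 15 (not isolated)
Conditions: TFAA (4 equiv), toluene, rt, 3 h; aq. NaHCO3 work-up, chromatography
Reagents that add atoms: none
Why: Mixed-anhydride esterification in which the acyl trifluoroacetate acylates the unhindered, non-chelated 4-OH of 9 while both hydrogen-bonded ortho-hydroxyls stay free, any O-trifluoroacetate being lost on aqueous work-up.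

## Compound list

1 | methyl acetoacetate (methyl 3-oxobutanoate) | CC(=O)CC(=O)OC | starting material
2 | methyl (E)-but-2-enoate (methyl crotonate) | C/C=C/C(=O)OC | starting material
3 | dimethyl 2-acetyl-3-methylpentanedioate (racemic diastereomer mixture, formed in situ as its sodium enolate) | CC(=O)C(C(=O)OC)C(C)CC(=O)OC | intermediate
4 | methyl 6-methyl-2,4-dioxocyclohexane-1-carboxylate (methyl dihydroorsellinate; racemic, enolised) | COC(=O)C1C(C)CC(=O)CC1=O | intermediate
5 | methyl 3-bromo-6-methyl-2,4-dioxocyclohexane-1-carboxylate (racemic, formed in situ) | COC(=O)C1C(C)CC(=O)C(Br)C1=O | intermediate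
6 | methyl 3,3-dibromo-6-methyl-2,4-dioxocyclohexane-1-carboxylate (racemic, formed in situ) | COC(=O)C1C(C)CC(=O)C(Br)(Br)C1=O | intermediate
7 | methyl 3-bromo-2,4-dihydroxy-6-methylbenzoate (methyl 3-bromoorsellinate, formed in situ) | COC(=O)c1c(C)cc(O)c(Br)c1O | intermediate
8 | methyl 3,5-dibromo-2,4-dihydroxy-6-methylbenzoate | COC(=O)c1c(C)c(Br)c(O)c(Br)c1O | intermediate
9 | methyl 2,4-dihydroxy-6-methylbenzoate (methyl orsellinate) | COC(=O)c1c(C)cc(O)cc1O | intermediate
10 | methyl 3-chloro-6-methyl-2,4-dioxocyclohexane-1-carboxylate (racemic, formed in situ) | COC(=O)C1C(C)CC(=O)C(Cl)C1=O | intermediate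
11 | methyl 3,3-dichloro-6-methyl-2,4-dioxocyclohexane-1-carboxylate (racemic, formed in situ) | COC(=O)C1C(C)CC(=O)C(Cl)(Cl)C1=O | intermediate
12 | methyl 3-chloro-2,4-dihydroxy-6-methylbenzoate | COC(=O)c1c(C)cc(O)c(Cl)c1O | intermediate
13 | methyl 3-chloro-2-hydroxy-4-methoxy-6-methylbenzoate | COC(=O)c1c(C)cc(OC)c(Cl)c1O | intermediate
14 | 3-chloro-2-hydroxy-4-methoxy-6-methylbenzoic acid | OC(=O)c1c(C)cc(OC)c(Cl)c1O | intermediate
15 | 3-chloro-2-hydroxy-4-methoxy-6-methylbenzoic trifluoroacetic anhydride (formed in situ) | O=C(OC(=O)C(F)(F)F)c1c(C)cc(OC)c(Cl)c1O | intermediate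
16 | methyl 4-[(3-chloro-2-hydroxy-4-methoxy-6-methylbenzoyl)oxy]-2-hydroxy-6-methylbenzoate (achiral) | COC(=O)c1c(C)cc(OC(=O)c2c(C)cc(OC)c(Cl)c2O)cc1O | target

## Summary

Total step count: 7.
Longest linear sequence: 5 steps (1 → 4 → 5 → 6 → 7); the methyl orsellinate branch (steps 2–3) joins at step 7.

## Steps most likely to fail

**Step 4 (gem-dichlorination and dehydrochlorinative aromatisation).** Positive-chlorine scrambling could give the 3,5-dichloro arene beside unaromatised dione, or hot chloride in DMF could attack the β-keto ester before aromatisation. The fallback sets out from 9. It is 4-O-methylated (MeI 1.05 equiv, K2CO3, acetone) to methyl 2-hydroxy-4-methoxy-6-methylbenzoate F1. F1 is then chlorinated on the arene ortho to the free phenol with SO2Cl2 (1.0 equiv) and catalytic 2,2,6,6-tetramethylpiperidine in toluene at 0 °C. This is an amine-directed ortho-chlorination, and the minor 5-chloro isomer is removed by chromatography. The fallback comes back to the route at 13.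

**Step 5 (selective mono-methylation).** The flanking chlorine acidifies both phenols, so dimethylation or poor 4-/2-selectivity is possible. The fallback sets out from 12. It is methylated exhaustively (MeI 3 equiv, K2CO3, DMF, 60 °C) to methyl 3-chloro-2,4-dimethoxy-6-methylbenzoate F2. Only the ether ortho to the ester is then cleaved with BCl3 (CH2Cl2, −78 → 0 °C; chelation-controlled demethylation). The fallback comes back at 13.

**Step 7 (direct coupling of the unprotected hydroxy acid).** The activated salicylic acid could self-condense or decarboxylate, or acylation of 9 could be sluggish. The fallback sets out from 13 and proceeds as follows: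
- The 2-OH is benzylated (BnBr, K2CO3, DMF, 60 °C) to methyl 2-(benzyloxy)-3-chloro-4-methoxy-6-methylbenzoate F3.
- Saponification (KOH, DMSO/H2O, 85 °C) gives 2-(benzyloxy)-3-chloro-4-methoxy-6-methylbenzoic acid F4.
- Oxalyl chloride with catalytic DMF in CH2Cl2 gives 2-(benzyloxy)-3-chloro-4-methoxy-6-methylbenzoyl chloride F5.
- F5 acylates 9 (pyridine, cat. DMAP, CH2Cl2, 0 °C → rt) to methyl 4-{[2-(benzyloxy)-3-chloro-4-methoxy-6-methylbenzoyl]oxy}-2-hydroxy-6-methylbenzoate F6.
- Hydrogenolysis of the benzyl ether (H2 1 atm, 5% Pd/C, EtOAc, rt, neutral, stopped at one equivalent so the aryl chloride survives) comes back to the route at 16.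

## Further compounds

F1 | step 4 | methyl 2-hydroxy-4-methoxy-6-methylbenzoate | COC(=O)c1c(C)cc(OC)cc1O
F2 | step 5 | methyl 3-chloro-2,4-dimethoxy-6-methylbenzoate | COC(=O)c1c(C)cc(OC)c(Cl)c1OC
F3 | step 7 | methyl 2-(benzyloxy)-3-chloro-4-methoxy-6-methylbenzoate | COC(=O)c1c(C)cc(OC)c(Cl)c1OCc1ccccc1
F4 | step 7 | 2-(benzyloxy)-3-chloro-4-methoxy-6-methylbenzoic acid | OC(=O)c1c(C)cc(OC)c(Cl)c1OCc1ccccc1
F5 | step 7 | 2-(benzyloxy)-3-chloro-4-methoxy-6-methylbenzoyl chloride | ClC(=O)c1c(C)cc(OC)c(Cl)c1OCc1ccccc1
F6 | step 7 | methyl 4-{[2-(benzyloxy)-3-chloro-4-methoxy-6-methylbenzoyl]oxy}-2-hydroxy-6-methylbenzoate | COC(=O)c1c(C)cc(OC(=O)c2c(C)cc(OC)c(Cl)c2OCc2ccccc2)cc1O
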